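**Assumption:** compounds 1, 5 and 21 are taken as catalogue compounds (5 and 21 as single enantiomers); elemane/germacrane numbering (C1–C15, side chain C1′–C4′) is used for all intermediates.

## Analysis of the target

- Compound 27 is an elemane sesquiterpene lactone. One cyclohexane ring (C5–C6–C7–C8–C9–C10) is trans-fused at C6/C7 to an α-methylene-γ-butyrolactone (O6–C12(=O)–C11(=C13H2)–C7).
- C10 is quaternary (methyl C14, vinyl C1=C2). C5 carries a 2-formylvinyl group (C3H2=C4–C15HO). O8 carries an (R)-3,4-dihydroxy-2-methylenebutanoate.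
- The ring has five stereocentres, (5R,6R,7R,8S,10S): H5α, H6β, H7α, H8β, 10β-methyl. Every ring substituent is equatorial except C14. The sixth centre, C3′ (R), is remote.
- The feature that decides the strategy is the hexa-1,5-diene C2=C1–C10–C5–C4=C3. Its central σ-bond C5–C10 is a ring bond and the formyl group sits on the inner olefinic carbon C4. This is a Cope retron; its [3,3] isomer is an (E,E)-cyclodeca-1(10),4-diene (a germacranolide) in which C5 and C10 are trigonal.
- Sensitive groups: three Michael acceptors (enal, α-methylene lactone, acrylate) and an aldehyde. The 4′-hydroxyl is γ to the ester carbonyl, so base would expel the C8 alcohol by lactonisation. A free O8 alkoxide can take over the lactone from O6.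
- The hard part is the vicinal pair C10 (quaternary) / C5 with two different alkenyl groups trans to each other, embedded in four contiguous ring centres, together with three exocyclic methylene groups that rule out late reductions or nucleophilic steps.

## Retrosynthetic reasoning

**Ester and diol (27 ⇒ 26 ⇒ 20 + 24).** The C8–O acyl bond is cut last-but-one so that the base-sensitive γ-hydroxy ester exists only at the end. The diol is carried as an acetonide (26) and released by acid. Acid 24 is a separate three-step branch from 21 (via 22 and 23), whose stereocentre becomes C3′.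

**Cope ring contraction (20 ⇒ 19 ⇒ 18).** The C5–C10 bond is cut and C2–C3 is joined, turning the cyclohexane of 20 into the ten-membered ring of 19. This removes the quaternary centre and the C5 centre at once: in 19 both are olefinic carbons whose geometry (E,E) encodes the trans relationship. The formyl group on C4 is the accelerating substituent, so 19 is generated from the allylic alcohol 18 and should rearrange in the same operation. The precursor 18 has only three stereocentres (C6–C8).

**Macrocyclisation and lactone (18 ⇒ 17 ⇒ 16 ⇒ 15).** The C6–C7 bond and the lactone C–O bond are cut together. Forward, a chromium-mediated allylation of the C6 enal by a 2-(bromomethyl)enoate closes the ten-membered ring, sets C6 and C7 under the influence of C8, and delivers the α-methylene lactone. This cut is preferred over others in the ring because it is the only one that creates stereocentres and the lactone in the same bond formation.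

**2-(Bromomethyl)enoate (15 ⇒ 14 ⇒ 13 ⇒ 12 ⇒ 11).** C7–C11 is cut: a Morita–Baylis–Hillman reaction brings in C11–C13 and an SN2′ bromination transposes the functionality. The two aldehydes of 13 come from diol 12, freed from 11 by removal of one orthogonal protecting group.

**Fragment union (11 ⇒ 4 + 9).** The sp3–sp2 bond C2–C1 is cut. A B-alkyl Suzuki–Miyaura coupling joins the hydroborated diene 4 to alkenyl iodide 9 with retention, so each trisubstituted olefin is made on a small fragment where its geometry is easy to control.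

**West fragment (4 ⇒ 3 ⇒ 2 ⇒ 1).** The C3–C4 bond is cut. Syn-addition of a vinyl copper reagent to ynoate 2 fixes the C4=C5 geometry and differentiates C6 (ester) from C15 (silyl ether).

**East fragment (9 ⇒ 8 ⇒ 6 ⇒ 5).** The C14–C10 and C9–C10 bonds are traced back to a carboalumination of alkyne 6 and an acetylide opening of epoxide 5. C8, the only purchased stereocentre of the core, comes from 5.

## Alternatives that were turned down

**Alternative 1: (textbook) conjugate addition to a preformed six-membered ring.**
- Disconnection: C10–C1 and C5–C4 on a cyclohexenone.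
- Forward key step: copper-mediated 1,4-addition of a vinyl nucleophile to enone A1 to create C10, trapping of the enolate at C5 with a three-carbon acrolein equivalent, then C6 reduction and elaboration of the isopropenyl group into the methylene lactone.
- Why turned down: the nucleophile should enter C10 anti to the C8 silyloxy group, giving 10α-methyl/10β-vinyl, the opposite of the target. Correcting this needs methyl addition to a vinyl-substituted dienone (1,6-addition competes) or a vinyl surrogate. The C5 substituent is sp2 and cannot be introduced by enolate alkylation next to the new quaternary centre. Stereocentres are set one at a time and the isopropenyl group needs oxidation at two carbons. The sequence is long and stereochemically mismatched.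

**Alternative 2: ring-A scission of a eudesmanolide.**
- Disconnection: the elemane as a 2,3-seco-eudesmane (retrosynthetic C2–C3 bond formation).
- Forward key step: oxidative cleavage of the C2=C3 olefin of A2 to a seco-diol, followed by twofold selenoxide elimination to unveil both terminal olefins.
- Why turned down: purchasable eudesmanolides have no oxygen at C8, an unactivated methylene, so A2 would itself need a long synthesis. The cleavage is incompatible with the 11(13)-olefin, which must be introduced later. C15 still needs allylic oxidation in the presence of three other olefins. A ring is built only to be cut.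

**Alternative 3: acyclic Claisen, then six-membered Barbier closure.**
- Disconnection: C6–C7 with lactone formation on an open chain, the C5/C10 pair set beforehand by an ester-enolate Claisen rearrangement.
- Forward key step: chromium-mediated cyclisation of aldehyde–allyl bromide A3.
- Why turned down: the Claisen step must set quaternary C10 and C5 in the absolute sense with only the remote C8 centre as control, so an external chiral controller is needed. A3 is an α-branched, β,γ-unsaturated aldehyde next to a quaternary centre, prone to epimerisation at C5 and to olefin migration into conjugation. Two further centres must then be set in a ring closure without conformational bias. The step count is no lower than the chosen route.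

Key step: step 14

## Route

Step 1
Reactants: 1 triisopropyl(prop-2-yn-1-yloxy)silane
Product: 2 methyl 4-((triisopropylsilyl)oxy)but-2-ynoate
Conditions: n-BuLi, THF, −78 °C; ClCO2Me, −78 → 0 °C
Reagents that add atoms: methyl chloroformate COC(=O)Cl
Why: Deprotonation of the terminal alkyne and C-acylation of the acetylide; the ester carbon becomes C6 and the propargylic CH2O becomes C15.

Step 2
Reactants: 2 methyl 4-((triisopropylsilyl)oxy)but-2-ynoate
Product: 3 methyl (2Z)-3-(((triisopropylsilyl)oxy)methyl)penta-2,4-dienoate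
Conditions: CH2=CHMgBr (2.2 equiv), CuI (1.1 equiv), THF, −78 °C; MeOH then aq. NH4Cl at −78 °C
Reagents that add atoms: vinylmagnesium bromide C=C[Mg]Br
Why: Syn-carbocupration (conjugate addition) of the vinyl cuprate to the ynoate and cold protonation with retention place the vinyl group (C3–C2) cis to H5 and trans to C6, which is the C4=C5 geometry needed in the ten-membered ring.

Step 3
Reactants: 3 methyl (2Z)-3-(((triisopropylsilyl)oxy)methyl)penta-2,4-dienoate
Product: 4 (2Z)-3-(((triisopropylsilyl)oxy)methyl)penta-2,4-dien-1-ol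
Conditions: DIBAL-H (2.3 equiv), CH2Cl2, −78 °C; Rochelle salt
Reagents that add atoms: none
Why: 1,2-Reduction of the conjugated ester to the allylic alcohol (C6–OH); the bulky TIPS group on O15 is chosen because it should not migrate to the neighbouring free hydroxyl in later basic steps.

Step 4
Reactants: 5 (S)-2-(((4-methoxybenzyl)oxy)methyl)oxirane
Product: 6 (S)-1-((4-methoxybenzyl)oxy)pent-4-yn-2-ol
Conditions: HC≡CLi·ethylenediamine, DMSO, 0 °C → rt
Reagents that add atoms: lithium acetylide (ethylenediamine complex) [Li]C#C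
Why: SN2 opening of the terminal epoxide at its unsubstituted carbon (C9); the C–O bond at the stereocentre is untouched, so the (S) centre of 5 becomes C8 (8α-O).

Step 5
Reactants: 6 (S)-1-((4-methoxybenzyl)oxy)pent-4-yn-2-ol
Product: 8 (2S,4E)-5-iodo-1-((4-methoxybenzyl)oxy)-4-methylpent-4-en-2-ol, via alkenylalane 7 (not isolated)
Conditions: Me3Al (3 equiv), Cp2ZrCl2 (0.3 equiv), CH2Cl2, 0 °C → rt; then I2, THF, −30 °C
Reagents that add atoms: trimethylaluminium C[Al](C)C; iodine II
Why: Zirconium-catalysed syn-carboalumination (Negishi carboalumination) puts methyl (C14) on the internal carbon (C10) and aluminium on the terminal carbon (C1); iodinolysis with retention gives the (E)-iodide and fixes the 1(10)E geometry.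

Step 6
Reactants: 8 (2S,4E)-5-iodo-1-((4-methoxybenzyl)oxy)-4-methylpent-4-en-2-ol
Product: 9 tert-butyl(((2S,4E)-5-iodo-1-((4-methoxybenzyl)oxy)-4-methylpent-4-en-2-yl)oxy)dimethylsilane
Conditions: TBSCl, imidazole, DMF, rt
Reagents that add atoms: tert-butyldimethylsilyl chloride CC(C)(C)[Si](C)(C)Cl
Why: Standard silylation of the secondary alcohol; TBS on O8 and TIPS on O15 form one set removed together in step 13, while PMB on O7 is orthogonal.

Step 7
Reactants: 4 (2Z)-3-(((triisopropylsilyl)oxy)methyl)penta-2,4-dien-1-ol; 9 tert-butyl(((2S,4E)-5-iodo-1-((4-methoxybenzyl)oxy)-4-methylpent-4-en-2-yl)oxy)dimethylsilane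
Product: 11 (2Z,6E,9S)-9-((tert-butyldimethylsilyl)oxy)-10-((4-methoxybenzyl)oxy)-7-methyl-3-(((triisopropylsilyl)oxy)methyl)deca-2,6-dien-1-ol, via B-alkyl-9-BBN adduct 10 (not isolated)
Conditions: 4, 9-BBN (2.2 equiv), THF, 0 °C → rt; then 9, Pd(dppf)Cl2 (5 mol %), AsPh3, aq. Cs2CO3, DMF, rt
Reagents that add atoms: none
Why: 9-BBN first converts the hydroxyl into a borinate and then hydroborates only the monosubstituted olefin of the 2-substituted diene at its terminus (C2). B-alkyl Suzuki–Miyaura coupling with the alkenyl iodide proceeds with retention and forms C2–C1, so both trisubstituted olefins of the future ring are in place with defined geometry.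

Step 8
Reactants: 11 (2Z,6E,9S)-9-((tert-butyldimethylsilyl)oxy)-10-((4-methoxybenzyl)oxy)-7-methyl-3-(((triisopropylsilyl)oxy)methyl)deca-2,6-dien-1-ol
Product: 12 (2Z,6E,9S)-9-((tert-butyldimethylsilyl)oxy)-7-methyl-3-(((triisopropylsilyl)oxy)methyl)deca-2,6-diene-1,10-diol
Conditions: DDQ, CH2Cl2/pH 7 buffer, 0 °C
Reagents that add atoms: none
Why: Oxidative cleavage of the p-methoxybenzyl ether; silyl ethers and olefins are inert, and any oxidation of the allylic alcohol to the enal converges in step 9.

Step 9
Reactants: 12 (2Z,6E,9S)-9-((tert-butyldimethylsilyl)oxy)-7-methyl-3-(((triisopropylsilyl)oxy)methyl)deca-2,6-diene-1,10-diol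
Product: 13 (2Z,6E,9S)-9-((tert-butyldimethylsilyl)oxy)-7-methyl-3-(((triisopropylsilyl)oxy)methyl)deca-2,6-dienedial
Conditions: Dess–Martin periodinane, NaHCO3, CH2Cl2, 0 °C → rt
Reagents that add atoms: none
Why: Buffered Dess–Martin oxidation of both primary alcohols should give the C6 enal and the α-silyloxy C7 aldehyde without loss of the 4Z geometry or the C8 configuration.

Step 10
Reactants: 13 (2Z,6E,9S)-9-((tert-butyldimethylsilyl)oxy)-7-methyl-3-(((triisopropylsilyl)oxy)methyl)deca-2,6-dienedial
Product: 14 methyl (4S,6E,10Z)-4-((tert-butyldimethylsilyl)oxy)-3-hydroxy-6-methyl-2-methylidene-12-oxo-10-(((triisopropylsilyl)oxy)methyl)dodeca-6,10-dienoate (C3 epimers)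
Conditions: methyl acrylate (excess), DABCO, MeOH (cat.), rt
Reagents that add atoms: methyl acrylate C=CC(=O)OC
Why: Morita–Baylis–Hillman reaction: the DABCO–acrylate zwitterion adds to the electrophilic α-silyloxy aldehyde (C7) and not to the β,β-disubstituted enal (C6), a poor electrophile for this reaction. The new carbinol centre forms as a mixture and is erased in step 11.

Step 11
Reactants: 14 methyl (4S,6E,10Z)-4-((tert-butyldimethylsilyl)oxy)-3-hydroxy-6-methyl-2-methylidene-12-oxo-10-(((triisopropylsilyl)oxy)methyl)dodeca-6,10-dienoate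
Product: 15 methyl (2Z,4S,6E,10Z)-2-(bromomethyl)-4-((tert-butyldimethylsilyl)oxy)-6-methyl-12-oxo-10-(((triisopropylsilyl)oxy)methyl)dodeca-2,6,10-trienoate
Conditions: NBS, Me2S, CH2Cl2, 0 °C → rt
Reagents that add atoms: N-bromosuccinimide O=C1CCC(=O)N1Br
Why: The alkoxysulfonium salt of the allylic alcohol is displaced by bromide in an SN2′ sense, giving the conjugated (2Z)-2-(bromomethyl)enoate with the ester trans to C8.

Step 12
Reactants: 15 methyl (2Z,4S,6E,10Z)-2-(bromomethyl)-4-((tert-butyldimethylsilyl)oxy)-6-methyl-12-oxo-10-(((triisopropylsilyl)oxy)methyl)dodeca-2,6,10-trienoate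
Product: 17 8α-(tert-butyldimethylsilyloxy)-15-(triisopropylsilyloxy)germacra-1(10)E,4Z,11(13)-trien-12,6α-olide (6βH,7αH,8βH), via hydroxy ester 16 (not isolated)
Conditions: CrCl2 (8 equiv), THF, 2 mM, slow addition, rt → 45 °C; aq. NH4Cl
Reagents that add atoms: none
Why: Nozaki–Hiyama–Kishi (chromium Barbier) allylation: the allylchromium(III) species adds through its γ-carbon (C7) to the C6 enal in a ten-membered ring closure, and the C6 alkoxide then acylates with the C12 ester to give the lactone. Anti (6,7-trans) addition is expected because only this arrangement fits the tether containing two E olefins, and attack on the allyl face anti to the C8 silyloxy group (C8–H eclipsing the olefin) should give H7/H8 anti, so that all three substituents of the C6–C9 bridge are pseudo-equatorial.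

Step 13
Reactants: 17 8α-(tert-butyldimethylsilyloxy)-15-(triisopropylsilyloxy)germacra-1(10)E,4Z,11(13)-trien-12,6α-olide
Product: 18 (6R,7R,8S)-8α,15-dihydroxygermacra-1(10)E,4Z,11(13)-trien-12,6α-olide (salonitenolide)
Conditions: HF·pyridine, pyridine, THF, 0 °C → rt
Reagents that add atoms: none
Why: Buffered HF·pyridine cleaves both silyl ethers; it is not basic enough to induce lactone migration to O8 and should not be acidic enough to trigger transannular cyclisation of the cyclodecadiene.

Step 14
Reactants: 18 (6R,7R,8S)-8α,15-dihydroxygermacra-1(10)E,4Z,11(13)-trien-12,6α-olide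
Product: 20 (5R,6R,7R,8S,10S)-8α-hydroxy-15-oxoelema-1,3,11(13)-trien-12,6α-olide, via germacranolide 15-aldehyde 19 (not isolated)
Conditions: activated MnO2 (excess), CH2Cl2, rt; filter; warm to 40–60 °C (benzene) if 19 persists
Reagents that add atoms: none
Why: MnO2 oxidises only the primary allylic C15 hydroxyl (the C8 hydroxyl is not allylic) to the 4Z-enal 19, whose hexa-1,5-diene C5=C4–C3–C2–C1=C10 now carries a formyl group on the inner carbon C4. This acceptor stabilises the diyl-like chair transition state, so the [3,3] shift (Cope rearrangement) should proceed at or slightly above room temperature; the closest known reaction type is the thermal germacrane-to-elemane Cope rearrangement of (E,E)-cyclodeca-1,5-dienes, which is strongly accelerated by a carbonyl group on C4. The cyclohexane ring C5–C10 is closed by transannular C5–C10 bond formation inside the ten-membered ring (sigmatropic ring contraction through a chair transition state) while C2–C3 is cleaved. C5 and C10 are set together: in the crossed conformer of the (E,E)-diene, with C14 and the formyl group on the same (β) face, the chair transition state translates the two E geometries into trans-disposed vinyl and formylvinyl groups, 10β-methyl and H5α. The face is dictated by the trans-fused lactone and the pseudo-equatorial C8 hydroxyl, which fix the conformation of the C6–C9 bridge. The step needs chemoselective oxidation (secured by the allylic/non-allylic difference of the two hydroxyls) and an equilibrium on the elemane side, which release of the cyclodecadiene strain and retained enal conjugation should secure.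

Step 15
Reactants: 21 (R)-4-(2-hydroxyethyl)-2,2-dimethyl-1,3-dioxolane
Product: 22 (R)-2-(2,2-dimethyl-1,3-dioxolan-4-yl)acetaldehyde
Conditions: Dess–Martin periodinane, NaHCO3, CH2Cl2, 0 °C → rt
Reagents that add atoms: none
Why: Dess–Martin oxidation of the primary alcohol; the stereocentre is β to the new carbonyl and not enolisable.

Step 16
Reactants: 22 (R)-2-(2,2-dimethyl-1,3-dioxolan-4-yl)acetaldehyde
Product: 23 (R)-2-(2,2-dimethyl-1,3-dioxolan-4-yl)acrylaldehyde
Conditions: 37% aq. CH2O, pyrrolidine (10 mol %), propionic acid (10 mol %), i-PrOH, 45 °C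
Reagents that add atoms: formaldehyde C=O
Why: Amine-catalysed α-methylenation of the aldehyde (Mannich condensation via the enamine, then elimination of the amine); the stereocentre is not touched, and the buffered conditions should suppress β-elimination of the dioxolane oxygen.

Step 17
Reactants: 23 (R)-2-(2,2-dimethyl-1,3-dioxolan-4-yl)acrylaldehyde
Product: 24 (R)-2-(2,2-dimethyl-1,3-dioxolan-4-yl)acrylic acid
Conditions: NaClO2, NaH2PO4, 2-methyl-2-butene, t-BuOH/H2O, 0 °C → rt
Reagents that add atoms: sodium chlorite [Na+].[O-]Cl=O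
Why: Pinnick oxidation converts the 2-substituted acrolein into the acrylic acid without touching the olefin or the acetonide.

Step 18
Reactants: 20 (5R,6R,7R,8S,10S)-8α-hydroxy-15-oxoelema-1,3,11(13)-trien-12,6α-olide; 24 (R)-2-(2,2-dimethyl-1,3-dioxolan-4-yl)acrylic acid
Product: 26 8α-[(R)-2-(2,2-dimethyl-1,3-dioxolan-4-yl)acryloyloxy]-15-oxoelema-1,3,11(13)-trien-12,6α-olide, via mixed anhydride 25 (not isolated)
Conditions: 24, 2,4,6-trichlorobenzoyl chloride, Et3N, THF, 0 °C; then 20, DMAP, toluene, rt
Reagents that add atoms: none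
Why: Yamaguchi esterification: the mixed anhydride acylates DMAP and the acylpyridinium transfers the acyl group to the only free hydroxyl (equatorial O8) of 20; no stereocentre is formed and C3′ is not epimerisable under these conditions.

Step 19
Reactants: 26 8α-[(R)-2-(2,2-dimethyl-1,3-dioxolan-4-yl)acryloyloxy]-15-oxoelema-1,3,11(13)-trien-12,6α-olide
Product: 27 CNP0204284.1 (target), 8α-[(R)-3,4-dihydroxy-2-methylenebutanoyloxy]-15-oxoelema-1,3,11(13)-trien-12,6α-olide
Conditions: AcOH/H2O (4:1), 40 °C
Reagents that add atoms: none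
Why: Acid-catalysed hydrolysis of the terminal isopropylidene acetal; acid is chosen because base would induce lactonisation of the 4′-hydroxyl onto the ester and Michael additions, whereas enal, lactone and ester should tolerate aqueous acetic acid.

## Compound list

1 | triisopropyl(prop-2-yn-1-yloxy)silane | C#CCO[Si](C(C)C)(C(C)C)C(C)C | starting material
2 | methyl 4-((triisopropylsilyl)oxy)but-2-ynoate | COC(=O)C#CCO[Si](C(C)C)(C(C)C)C(C)C | intermediate
3 | methyl (2Z)-3-(((triisopropylsilyl)oxy)methyl)penta-2,4-dienoate | COC(=O)/C=C(/C=C)CO[Si](C(C)C)(C(C)C)C(C)C | intermediate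
4 | (2Z)-3-(((triisopropylsilyl)oxy)methyl)penta-2,4-dien-1-ol | OC/C=C(/C=C)CO[Si](C(C)C)(C(C)C)C(C)C | intermediate
5 | (S)-2-(((4-methoxybenzyl)oxy)methyl)oxirane | COc1ccc(COC[C@@H]2CO2)cc1 | starting material
6 | (S)-1-((4-methoxybenzyl)oxy)pent-4-yn-2-ol | COc1ccc(COC[C@@H](O)CC#C)cc1 | intermediate
7 | dimethylaluminium (2S,4E)-5-(dimethylalumanyl)-1-((4-methoxybenzyl)oxy)-4-methylpent-4-en-2-olate (alkenylalane) | COc1ccc(COC[C@@H](O[Al](C)C)C/C(C)=C/[Al](C)C)cc1 | intermediate
8 | (2S,4E)-5-iodo-1-((4-methoxybenzyl)oxy)-4-methylpent-4-en-2-ol | COc1ccc(COC[C@@H](O)C/C(C)=C/I)cc1 | intermediate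
9 | tert-butyl(((2S,4E)-5-iodo-1-((4-methoxybenzyl)oxy)-4-methylpent-4-en-2-yl)oxy)dimethylsilane | COc1ccc(COC[C@@H](O[Si](C)(C)C(C)(C)C)C/C(C)=C/I)cc1 | intermediate
10 | 9-[(3Z)-5-((9-borabicyclo[3.3.1]nonan-9-yl)oxy)-3-(((triisopropylsilyl)oxy)methyl)pent-3-en-1-yl]-9-borabicyclo[3.3.1]nonane (B-alkyl-9-BBN adduct) | O(B1C2CCCC1CCC2)C/C=C(/CCB1C2CCCC1CCC2)CO[Si](C(C)C)(C(C)C)C(C)C | intermediate
11 | (2Z,6E,9S)-9-((tert-butyldimethylsilyl)oxy)-10-((4-methoxybenzyl)oxy)-7-methyl-3-(((triisopropylsilyl)oxy)methyl)deca-2,6-dien-1-ol | OC/C=C(/CC/C=C(\C)C[C@H](O[Si](C)(C)C(C)(C)C)COCc1ccc(OC)cc1)CO[Si](C(C)C)(C(C)C)C(C)C | intermediate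
12 | (2Z,6E,9S)-9-((tert-butyldimethylsilyl)oxy)-7-methyl-3-(((triisopropylsilyl)oxy)methyl)deca-2,6-diene-1,10-diol | OC/C=C(/CC/C=C(\C)C[C@H](O[Si](C)(C)C(C)(C)C)CO)CO[Si](C(C)C)(C(C)C)C(C)C | intermediate
13 | (2Z,6E,9S)-9-((tert-butyldimethylsilyl)oxy)-7-methyl-3-(((triisopropylsilyl)oxy)methyl)deca-2,6-dienedial | O=C/C=C(/CC/C=C(\C)C[C@H](O[Si](C)(C)C(C)(C)C)C=O)CO[Si](C(C)C)(C(C)C)C(C)C | intermediate
14 | methyl (4S,6E,10Z)-4-((tert-butyldimethylsilyl)oxy)-3-hydroxy-6-methyl-2-methylidene-12-oxo-10-(((triisopropylsilyl)oxy)methyl)dodeca-6,10-dienoate (C3 epimers) | COC(=O)C(=C)C(O)[C@@H](O[Si](C)(C)C(C)(C)C)C/C(C)=C/CC/C(CO[Si](C(C)C)(C(C)C)C(C)C)=C/C=O | intermediate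
15 | methyl (2Z,4S,6E,10Z)-2-(bromomethyl)-4-((tert-butyldimethylsilyl)oxy)-6-methyl-12-oxo-10-(((triisopropylsilyl)oxy)methyl)dodeca-2,6,10-trienoate | COC(=O)/C(CBr)=C/[C@@H](O[Si](C)(C)C(C)(C)C)C/C(C)=C/CC/C(CO[Si](C(C)C)(C(C)C)C(C)C)=C/C=O | intermediate
16 | methyl 8α-(tert-butyldimethylsilyloxy)-6α-hydroxy-15-(triisopropylsilyloxy)germacra-1(10)E,4Z,11(13)-trien-12-oate (hydroxy ester) | C/C1=C\CC/C(CO[Si](C(C)C)(C(C)C)C(C)C)=C/[C@@H](O)[C@H](C(=C)C(=O)OC)[C@@H](O[Si](C)(C)C(C)(C)C)C1 | intermediate
17 | 8α-(tert-butyldimethylsilyloxy)-15-(triisopropylsilyloxy)germacra-1(10)E,4Z,11(13)-trien-12,6α-olide | C/C1=C\CC/C(CO[Si](C(C)C)(C(C)C)C(C)C)=C/[C@H]2OC(=O)C(=C)[C@@H]2[C@@H](O[Si](C)(C)C(C)(C)C)C1 | intermediate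
18 | (6R,7R,8S)-8α,15-dihydroxygermacra-1(10)E,4Z,11(13)-trien-12,6α-olide (salonitenolide) | C/C1=C\CC/C(CO)=C/[C@H]2OC(=O)C(=C)[C@@H]2[C@@H](O)C1 | intermediate
19 | 8α-hydroxy-15-oxogermacra-1(10)E,4Z,11(13)-trien-12,6α-olide (germacranolide 15-aldehyde) | C/C1=C\CC/C(C=O)=C/[C@H]2OC(=O)C(=C)[C@@H]2[C@@H](O)C1 | intermediate
20 | (5R,6R,7R,8S,10S)-8α-hydroxy-15-oxoelema-1,3,11(13)-trien-12,6α-olide | C=C[C@]1(C)C[C@H](O)[C@H]2C(=C)C(=O)O[C@@H]2[C@H]1C(=C)C=O | intermediate
21 | (R)-4-(2-hydroxyethyl)-2,2-dimethyl-1,3-dioxolane | OCC[C@@H]1COC(C)(C)O1 | starting material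
22 | (R)-2-(2,2-dimethyl-1,3-dioxolan-4-yl)acetaldehyde | O=CC[C@@H]1COC(C)(C)O1 | intermediate
23 | (R)-2-(2,2-dimethyl-1,3-dioxolan-4-yl)acrylaldehyde | C=C(C=O)[C@@H]1COC(C)(C)O1 | intermediate
24 | (R)-2-(2,2-dimethyl-1,3-dioxolan-4-yl)acrylic acid | C=C(C(=O)O)[C@@H]1COC(C)(C)O1 | intermediate
25 | (R)-2-(2,2-dimethyl-1,3-dioxolan-4-yl)acrylic 2,4,6-trichlorobenzoic anhydride (mixed anhydride) | C=C(C(=O)OC(=O)c1c(Cl)cc(Cl)cc1Cl)[C@@H]1COC(C)(C)O1 | intermediate
26 | 8α-[(R)-2-(2,2-dimethyl-1,3-dioxolan-4-yl)acryloyloxy]-15-oxoelema-1,3,11(13)-trien-12,6α-olide | C=C[C@]1(C)C[C@H](OC(=O)C(=C)[C@@H]3COC(C)(C)O3)[C@H]2C(=C)C(=O)O[C@@H]2[C@H]1C(=C)C=O | intermediate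
27 | CNP0204284.1, 8α-[(R)-3,4-dihydroxy-2-methylenebutanoyloxy]-15-oxoelema-1,3,11(13)-trien-12,6α-olide | C=C[C@]1(C)C[C@H](OC(=O)C(=C)[C@@H](O)CO)[C@H]2C(=C)C(=O)O[C@@H]2[C@H]1C(=C)C=O | target

## Step count and least certain steps

Total step count: 19. Longest linear sequence: 13 steps (from 5 through steps 4–14, 18 and 19; equally from 1 through steps 1–3, 7–14, 18 and 19).

**Step 14 (key step).**
- What may go wrong: the rearrangement of 19 may be slow at ambient temperature, leaving the strained enal exposed to over-oxidation on manganese dioxide or to transannular ene-type cyclisation. Less likely, rearrangement through a minor ring conformer could give poor facial selectivity at C5/C10.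
- Fallback (oxidation and rearrangement uncoupled): set out from 17 and run the Cope rearrangement thermally at the silyl ether stage (degassed toluene, BHT, 190–200 °C, sealed tube) to give 8α-(tert-butyldimethylsilyloxy)-15-(triisopropylsilyloxy)elema-1,3,11(13)-trien-12,6α-olide F1. Desilylation with HF·pyridine gives the acid-insensitive 8α,15-dihydroxyelema-1,3,11(13)-trien-12,6α-olide F2. MnO2 oxidation of its allylic C15 alcohol returns to the route at 20.

**Step 12.**
- What may go wrong: oligomerisation instead of ten-membered ring closure, loss of silyloxide from the allylchromium species (diene formation), or syn addition that leads to the 6,7-cis lactone.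
- Fallback (C6 set by inversion instead of by the cyclisation): set out from 15; if the cyclisation under the same conditions delivers the C6 epimer, 8α-(tert-butyldimethylsilyloxy)-15-(triisopropylsilyloxy)germacra-1(10)E,4Z,11(13)-trien-12,6β-olide F3, saponify it (LiOH, THF/H2O; acidify carefully to pH 5 at 0 °C) to the 6β-hydroxy acid F4. Mitsunobu lactonisation (PPh3, DIAD, THF, high dilution) with inversion at C6 returns to the route at 17.

**Step 10.**
- What may go wrong: slow addition to the hindered α-silyloxy aldehyde, during which epimerisation at C8 and Z/E drift of the enal by reversible amine addition can compete.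
- Fallback (acrylate unit installed before the fragment union, with no enal present): set out from 9. DDQ removes the PMB group to give (2S,4E)-2-((tert-butyldimethylsilyl)oxy)-5-iodo-4-methylpent-4-en-1-ol F5. Dess–Martin oxidation gives (2S,4E)-2-((tert-butyldimethylsilyl)oxy)-5-iodo-4-methylpent-4-enal F6. The preformed α-(methoxycarbonyl)vinylaluminium reagent (methyl propiolate, DIBAL-H, NMO, THF) adds to give methyl (4S,6E)-4-((tert-butyldimethylsilyl)oxy)-3-hydroxy-7-iodo-6-methyl-2-methylidenehept-6-enoate F7. B-alkyl Suzuki–Miyaura coupling of F7 with borane 10 gives methyl (4S,6E,10Z)-4-((tert-butyldimethylsilyl)oxy)-3,12-dihydroxy-6-methyl-2-methylidene-10-(((triisopropylsilyl)oxy)methyl)dodeca-6,10-dienoate F8. MnO2 oxidises only its primary, electron-rich allylic alcohol and returns to the route at 14.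

## Further compounds

F1 | step 14 | 8α-(tert-butyldimethylsilyloxy)-15-(triisopropylsilyloxy)elema-1,3,11(13)-trien-12,6α-olide | C=C[C@]1(C)C[C@H](O[Si](C)(C)C(C)(C)C)[C@H]2C(=C)C(=O)O[C@@H]2[C@H]1C(=C)CO[Si](C(C)C)(C(C)C)C(C)C
F2 | step 14 | 8α,15-dihydroxyelema-1,3,11(13)-trien-12,6α-olide | C=C[C@]1(C)C[C@H](O)[C@H]2C(=C)C(=O)O[C@@H]2[C@H]1C(=C)CO
F3 | step 12 | 8α-(tert-butyldimethylsilyloxy)-15-(triisopropylsilyloxy)germacra-1(10)E,4Z,11(13)-trien-12,6β-olide (C6 epimer of 17) | C/C1=C\CC/C(CO[Si](C(C)C)(C(C)C)C(C)C)=C/[C@@H]2OC(=O)C(=C)[C@@H]2[C@@H](O[Si](C)(C)C(C)(C)C)C1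
F4 | step 12 | 8α-(tert-butyldimethylsilyloxy)-6β-hydroxy-15-(triisopropylsilyloxy)germacra-1(10)E,4Z,11(13)-trien-12-oic acid | C/C1=C\CC/C(CO[Si](C(C)C)(C(C)C)C(C)C)=C/[C@H](O)[C@H](C(=C)C(=O)O)[C@@H](O[Si](C)(C)C(C)(C)C)C1
F5 | step 10 | (2S,4E)-2-((tert-butyldimethylsilyl)oxy)-5-iodo-4-methylpent-4-en-1-ol | OC[C@@H](O[Si](C)(C)C(C)(C)C)C/C(C)=C/I
F6 | step 10 | (2S,4E)-2-((tert-butyldimethylsilyl)oxy)-5-iodo-4-methylpent-4-enal | O=C[C@@H](O[Si](C)(C)C(C)(C)C)C/C(C)=C/I
F7 | step 10 | methyl (4S,6E)-4-((tert-butyldimethylsilyl)oxy)-3-hydroxy-7-iodo-6-methyl-2-methylidenehept-6-enoate | COC(=O)C(=C)C(O)[C@@H](O[Si](C)(C)C(C)(C)C)C/C(C)=C/I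
F8 | step 10 | methyl (4S,6E,10Z)-4-((tert-butyldimethylsilyl)oxy)-3,12-dihydroxy-6-methyl-2-methylidene-10-(((triisopropylsilyl)oxy)methyl)dodeca-6,10-dienoate | COC(=O)C(=C)C(O)[C@@H](O[Si](C)(C)C(C)(C)C)C/C(C)=C/CC/C(CO[Si](C(C)C)(C(C)C)C(C)C)=C/CO
A1 | alternative 1 | (5S,6R)-5-((tert-butyldimethylsilyl)oxy)-3-methyl-6-(prop-1-en-2-yl)cyclohex-2-en-1-one | O=C1C=C(C)C[C@H](O[Si](C)(C)C(C)(C)C)[C@H]1C(C)=C
A2 | alternative 2 | 8α-(tert-butyldimethylsilyloxy)-4α-methyl-eudesma-2,11(13)-dien-12,6α-olide (5αH,10β-methyl) | C[C@@H]1C=CC[C@]2(C)C[C@H](O[Si](C)(C)C(C)(C)C)[C@H]3C(=C)C(=O)O[C@@H]3[C@@H]12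
A3 | alternative 3 | methyl (2Z)-2-(bromomethyl)-4-((tert-butyldimethylsilyl)oxy)-8-(((tert-butyldimethylsilyl)oxy)methyl)-7-formyl-6-methyl-6-vinylnona-2,8-dienoate with C4, C6 and C7 configured as C8, C10 and C5 of the target | C=C[C@](C)(C[C@H](O[Si](C)(C)C(C)(C)C)/C=C(\CBr)C(=O)OC)[C@@H](C=O)C(=C)CO[Si](C)(C)C(C)(C)C
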